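**Plan**

- Retrosynthesis: the O-protecting groups come off last. The ring A aryl–acyl bond is cut next (Friedel–Crafts), then ring C at O1–C2, C3–C4 and C4–C4a. Ring B is cut at C8a–C8 and C6–C7 into 3-ethoxy-2-methylcyclobutenone and a siloxyalkyne that already carries ring A on its propargylic CH2. The alkyne goes back to 2,4,6-trihydroxytoluene.
- Enabling feature: ring B is a benzene with oxygen on C5, C7 and C8a and carbon on C6 and C8. A vinylketene supplies C8a(=O), C6(Me), C5(OEt) and C4a(H2); an ynol silyl ether supplies C8(CH2Ar) and C7(OSi). The three oxygens are therefore born as OH, OSi and OEt, and only the C8a hydroxyl can later close the pyranone.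
- Forward order: ring A is bought and homologated to the siloxyalkyne. Ring B arises by benzannulation. Ring C follows by phenol-directed ortho-formylation, alkenyl addition, oxidation and oxa-Michael closure. Ring A is then acylated and all ethers are cleaved.
- Stereochemistry: the target has no stereocentre. The carbinols and the cyclobutenone adduct met on the way are racemic and their centres are erased in the next operation.

Key step: step 7

Remark: positions are numbered as in the chromanone (O1, C2–C4, C4a, C5–C8, C8a); ring A is the acylphloroglucinol ring.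
Remark: 1-ethoxyprop-1-yne, HC≡CMgBr and Me2C=CHMgBr are taken as commercial reagents or solutions.

**Route**

Step 1
Reactants: 1 2,4,6-trihydroxytoluene
Product: 3 2,4,6-trihydroxy-3-methylbenzaldehyde, via iminium chloride 2 (not isolated)
Conditions: POCl3, DMF, EtOAc, 0 °C → rt; then H2O, 50 °C
Reagents that add atoms: N,N-dimethylformamide CN(C)C=O; water O
Why: Vilsmeier–Haack formylation, in which the chloroiminium ion attacks one of the two equivalent free positions of the phloroglucinol and the resulting iminium deactivates the ring against a second formylation before it is hydrolysed.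

Step 2
Reactants: 3 2,4,6-trihydroxy-3-methylbenzaldehyde
Product: 4 2,4,6-tris(benzyloxy)-3-methylbenzaldehyde
Conditions: BnBr, K2CO3, DMF, 60 °C
Reagents that add atoms: benzyl bromide BrCc1ccccc1
Why: Williamson etherification, in which the formyl group lowers the carbon nucleophilicity of the phloroglucinol ring so that O-benzylation of all three phenoxides should prevail over C-benzylation.

Step 3
Reactants: 4 2,4,6-tris(benzyloxy)-3-methylbenzaldehyde
Product: 5 rac-1-[2,4,6-tris(benzyloxy)-3-methylphenyl]prop-2-yn-1-ol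
Conditions: HC≡CMgBr, THF, 0 °C; aq NH4Cl
Reagents that add atoms: ethynylmagnesium bromide C#C[Mg]Br
Why: Grignard 1,2-addition of an alkynylmagnesium halide to a 2,6-dialkoxybenzaldehyde, giving a racemic carbinol whose stereocentre is removed in step 4.

Step 4
Reactants: 5 rac-1-[2,4,6-tris(benzyloxy)-3-methylphenyl]prop-2-yn-1-ol
Product: 6 1,3,5-tris(benzyloxy)-2-methyl-4-(prop-2-yn-1-yl)benzene
Conditions: Et3SiH (excess), CF3CO2H, CH2Cl2, −40 → 0 °C
Reagents that add atoms: none
Why: Ionic (SN1) deoxygenation, in which acid ionises the carbinol to a propargylic cation stabilised by the 2,4,6-trialkoxyaryl group and excess silane should deliver hydride to the benzylic carbon before the cation can arylate a second molecule.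

Step 5
Reactants: 6 1,3,5-tris(benzyloxy)-2-methyl-4-(prop-2-yn-1-yl)benzene
Product: 9 triisopropyl({3-[2,4,6-tris(benzyloxy)-3-methylphenyl]prop-1-yn-1-yl}oxy)silane, via lithium acetylide 7 (not isolated), via lithium ynolate 8 (not isolated)
Conditions: LiN(SiMe3)2, THF, −78 °C; t-BuOOLi (from t-BuOOH and LiN(SiMe3)2), −78 → 0 °C; i-Pr3SiOTf, −78 → 0 °C
Reagents that add atoms: tert-butyl hydroperoxide CC(C)(C)OO; triisopropylsilyl trifluoromethanesulfonate CC(C)[Si](OS(=O)(=O)C(F)(F)F)(C(C)C)C(C)C
Why: Julia-type oxygenation of a lithium acetylide by lithium tert-butyl peroxide followed by O-silylation of the ynolate with a bulky silyl triflate, the acetylenic hydrogen being far more acidic than the benzylic CH2 so that no allene isomerisation is expected at low temperature.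

Step 6
Reactants: 10 1-ethoxyprop-1-yne; 11 acetyl chloride
Product: 13 3-ethoxy-2-methylcyclobut-2-en-1-one, via ketene 12 (not isolated)
Conditions: Et3N, Et2O, 0 °C → rt, slow addition of 11
Reagents that add atoms: none
Why: Ketene–alkyne [2+2] cycloaddition, in which ketene made by dehydrochlorination of the acid chloride bonds through its carbonyl carbon to the methyl-bearing (nucleophilic) carbon of the ynol ether.

Step 7
Reactants: 13 3-ethoxy-2-methylcyclobut-2-en-1-one; 9 triisopropyl({3-[2,4,6-tris(benzyloxy)-3-methylphenyl]prop-1-yn-1-yl}oxy)silane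
Product: 17 2-{[2,4,6-tris(benzyloxy)-3-methylphenyl]methyl}-5-ethoxy-4-methyl-3-[(triisopropylsilyl)oxy]phenol, via vinylketene 14 (not isolated), via cyclobutenone adduct 15 (not isolated), via dienylketene 16 (not isolated)
Conditions: toluene, 110 °C, sealed vessel, slow addition of 13 to 9
Reagents that add atoms: none
Why: Heating opens 13 by four-electron electrocyclic cleavage to vinylketene 14, whose carbonyl carbon is attacked by the alkyne carbon of 9 remote from oxygen (the one bearing the benzylic CH2) while its α-carbon bonds to the silyloxy carbon, giving adduct 15; 15 opens again to dienylketene 16, which closes and tautomerises to the phenol. This is a Danheiser benzannulation of a cyclobutenone with a siloxyalkyne, the variant that gives resorcinol monosilyl ethers. Ring B is closed by thermal six-electron (disrotatory) electrocyclisation of 16 between the ketene carbon (C8a) and the terminal CH2 (C4a), after the [2+2] step has made the C8a–C8 and C6–C7 bonds. No stereocentre is created in 17; the quaternary carbon of 15 is racemic and vanishes on ring opening. The step needs regiocontrol in the ketene–alkyne cycloaddition, and the polarisation of the siloxyalkyne secures it, so that the bridge sits ortho to the one free hydroxyl and the three ring oxygens emerge as OH, OSi(i-Pr)3 and OEt. Slow addition of 13 keeps 14 dilute so that it should be trapped by 9 and not by the phenol 17.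

Step 8
Reactants: 17 2-{[2,4,6-tris(benzyloxy)-3-methylphenyl]methyl}-5-ethoxy-4-methyl-3-[(triisopropylsilyl)oxy]phenol
Product: 18 3-{[2,4,6-tris(benzyloxy)-3-methylphenyl]methyl}-6-ethoxy-2-hydroxy-5-methyl-4-[(triisopropylsilyl)oxy]benzaldehyde
Conditions: MgCl2, Et3N, (CH2O)n, MeCN, reflux
Reagents that add atoms: paraformaldehyde (formaldehyde unit) C=O
Why: Magnesium-phenoxide-directed ortho-formylation (Casnati–Skattebøl), in which formaldehyde is delivered inside the magnesium phenoxide chelate to the only free ortho carbon of ring B (C4a) and a second formaldehyde oxidises the hydroxymethyl stage, so that ring A, which has no free phenol, should stay untouched.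

Step 9
Reactants: 18 3-{[2,4,6-tris(benzyloxy)-3-methylphenyl]methyl}-6-ethoxy-2-hydroxy-5-methyl-4-[(triisopropylsilyl)oxy]benzaldehyde
Product: 19 rac-2-{[2,4,6-tris(benzyloxy)-3-methylphenyl]methyl}-5-ethoxy-6-(1-hydroxy-3-methylbut-2-en-1-yl)-4-methyl-3-[(triisopropylsilyl)oxy]phenol
Conditions: Me2C=CHMgBr (3 equiv), THF, −78 → 0 °C; cold aq NH4Cl; crude product used at once
Reagents that add atoms: 2-methylprop-1-en-1-ylmagnesium bromide CC(C)=C[Mg]Br
Why: Grignard addition to a salicylaldehyde, in which the first equivalent forms the magnesium phenoxide and the second adds to the chelated aldehyde, giving a racemic carbinol that is oxidised directly because it ionises easily.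

Step 10
Reactants: 19 rac-2-{[2,4,6-tris(benzyloxy)-3-methylphenyl]methyl}-5-ethoxy-6-(1-hydroxy-3-methylbut-2-en-1-yl)-4-methyl-3-[(triisopropylsilyl)oxy]phenol
Product: 21 8-{[2,4,6-tris(benzyloxy)-3-methylphenyl]methyl}-5-ethoxy-2,2,6-trimethyl-7-[(triisopropylsilyl)oxy]-2,3-dihydro-4H-chromen-4-one, via enone 20 (not isolated)
Conditions: MnO2, CH2Cl2, rt; filter; then DBU (cat.), CH2Cl2, rt
Reagents that add atoms: none
Why: MnO2 oxidation of an allylic benzylic alcohol followed by base-catalysed 6-endo-trig oxa-Michael addition of the C8a phenol to the β,β-dimethyl enone, the standard closure of a 2,2-dimethylchroman-4-one (ring C).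

Step 11
Reactants: 21 8-{[2,4,6-tris(benzyloxy)-3-methylphenyl]methyl}-5-ethoxy-2,2,6-trimethyl-7-[(triisopropylsilyl)oxy]-2,3-dihydro-4H-chromen-4-one
Product: 22 8-{[2,4,6-tris(benzyloxy)-3-methyl-5-(2-methylpropanoyl)phenyl]methyl}-5-ethoxy-2,2,6-trimethyl-7-[(triisopropylsilyl)oxy]-2,3-dihydro-4H-chromen-4-one
Conditions: i-PrCO2H, (CF3CO)2O, CH2Cl2, 0 °C → rt
Reagents that add atoms: 2-methylpropanoic acid CC(C)C(=O)O
Why: Friedel–Crafts acylation through the mixed trifluoroacetic anhydride at the only aromatic C–H left on either oxygenated ring (ring A, flanked by two benzyloxy groups), the metal-free conditions avoiding chelation-driven loss of the benzyl ethers next to the new ketone.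

Step 12
Reactants: 22 8-{[2,4,6-tris(benzyloxy)-3-methyl-5-(2-methylpropanoyl)phenyl]methyl}-5-ethoxy-2,2,6-trimethyl-7-[(triisopropylsilyl)oxy]-2,3-dihydro-4H-chromen-4-one
Product: 23 8-{[2,4,6-tris(benzyloxy)-3-methyl-5-(2-methylpropanoyl)phenyl]methyl}-5-ethoxy-7-hydroxy-2,2,6-trimethyl-2,3-dihydro-4H-chromen-4-one
Conditions: Bu4NF, AcOH, THF, 0 °C
Reagents that add atoms: none
Why: Fluoride cleavage of an aryl silyl ether, buffered with acetic acid so that the phenoxide formed does not trigger retro-oxa-Michael opening of ring C.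

Step 13
Reactants: 23 8-{[2,4,6-tris(benzyloxy)-3-methyl-5-(2-methylpropanoyl)phenyl]methyl}-5-ethoxy-7-hydroxy-2,2,6-trimethyl-2,3-dihydro-4H-chromen-4-one
Product: 24 5,7-dihydroxy-2,2,6-trimethyl-8-{[2,4,6-trihydroxy-3-methyl-5-(2-methylpropanoyl)phenyl]methyl}-2,3-dihydro-4H-chromen-4-one (CNP0186856.0)
Conditions: BCl3 (excess), C6HMe5, CH2Cl2, −78 → 0 °C; then H2O
Reagents that add atoms: none
Why: BCl3 dealkylation, in which the benzyl ethers are cleaved at low temperature with pentamethylbenzene trapping the benzyl cations, and the C5 ethyl ether, held in a six-membered boron chelate with the C4 carbonyl, should be cleaved by chloride on warming, no free ring position remaining for C-benzylation.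

**Compound list**

1 | 2,4,6-trihydroxytoluene | Cc1c(O)cc(O)cc1O | starting material
2 | N-[(2,4,6-trihydroxy-3-methylphenyl)methylidene]-N-methylmethanaminium chloride | C[N+](C)=Cc1c(O)cc(O)c(C)c1O.[Cl-] | intermediate
3 | 2,4,6-trihydroxy-3-methylbenzaldehyde | O=Cc1c(O)cc(O)c(C)c1O | intermediate
4 | 2,4,6-tris(benzyloxy)-3-methylbenzaldehyde | O=Cc1c(OCc2ccccc2)cc(OCc2ccccc2)c(C)c1OCc1ccccc1 | intermediate
5 | rac-1-[2,4,6-tris(benzyloxy)-3-methylphenyl]prop-2-yn-1-ol | C#CC(O)c1c(OCc2ccccc2)cc(OCc2ccccc2)c(C)c1OCc1ccccc1 | intermediate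
6 | 1,3,5-tris(benzyloxy)-2-methyl-4-(prop-2-yn-1-yl)benzene | C#CCc1c(OCc2ccccc2)cc(OCc2ccccc2)c(C)c1OCc1ccccc1 | intermediate
7 | {3-[2,4,6-tris(benzyloxy)-3-methylphenyl]prop-1-yn-1-yl}lithium | [Li]C#CCc1c(OCc2ccccc2)cc(OCc2ccccc2)c(C)c1OCc1ccccc1 | intermediate
8 | lithium 3-[2,4,6-tris(benzyloxy)-3-methylphenyl]prop-1-yn-1-olate | [Li]OC#CCc1c(OCc2ccccc2)cc(OCc2ccccc2)c(C)c1OCc1ccccc1 | intermediate
9 | triisopropyl({3-[2,4,6-tris(benzyloxy)-3-methylphenyl]prop-1-yn-1-yl}oxy)silane | CC(C)[Si](OC#CCc1c(OCc2ccccc2)c(C)c(OCc2ccccc2)cc1OCc1ccccc1)(C(C)C)C(C)C | intermediate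
10 | 1-ethoxyprop-1-yne | CCOC#CC | starting material
11 | acetyl chloride | CC(=O)Cl | starting material
12 | ketene (ethenone) | C=C=O | intermediate
13 | 3-ethoxy-2-methylcyclobut-2-en-1-one | CCOC1=C(C)C(=O)C1 | intermediate
14 | 3-ethoxy-2-methylbuta-1,3-dien-1-one | CCOC(=C)C(C)=C=O | intermediate
15 | rac-2-{[2,4,6-tris(benzyloxy)-3-methylphenyl]methyl}-4-(1-ethoxyethenyl)-4-methyl-3-[(triisopropylsilyl)oxy]cyclobut-2-en-1-one | CCOC(=C)C1(C)C(=O)C(Cc2c(OCc3ccccc3)c(C)c(OCc3ccccc3)cc2OCc2ccccc2)=C1O[Si](C(C)C)(C(C)C)C(C)C | intermediate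
16 | (3E)-2-{[2,4,6-tris(benzyloxy)-3-methylphenyl]methyl}-5-ethoxy-4-methyl-3-[(triisopropylsilyl)oxy]hexa-1,3,5-trien-1-one | O=C=C(Cc1c(OCc2ccccc2)c(C)c(OCc2ccccc2)cc1OCc1ccccc1)/C(O[Si](C(C)C)(C(C)C)C(C)C)=C(/C)C(OCC)=C | intermediate
17 | 2-{[2,4,6-tris(benzyloxy)-3-methylphenyl]methyl}-5-ethoxy-4-methyl-3-[(triisopropylsilyl)oxy]phenol | CCOc1cc(O)c(Cc2c(OCc3ccccc3)c(C)c(OCc3ccccc3)cc2OCc2ccccc2)c(O[Si](C(C)C)(C(C)C)C(C)C)c1C | intermediate
18 | 3-{[2,4,6-tris(benzyloxy)-3-methylphenyl]methyl}-6-ethoxy-2-hydroxy-5-methyl-4-[(triisopropylsilyl)oxy]benzaldehyde | CCOc1c(C=O)c(O)c(Cc2c(OCc3ccccc3)c(C)c(OCc3ccccc3)cc2OCc2ccccc2)c(O[Si](C(C)C)(C(C)C)C(C)C)c1C | intermediate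
19 | rac-2-{[2,4,6-tris(benzyloxy)-3-methylphenyl]methyl}-5-ethoxy-6-(1-hydroxy-3-methylbut-2-en-1-yl)-4-methyl-3-[(triisopropylsilyl)oxy]phenol | CCOc1c(C(O)C=C(C)C)c(O)c(Cc2c(OCc3ccccc3)c(C)c(OCc3ccccc3)cc2OCc2ccccc2)c(O[Si](C(C)C)(C(C)C)C(C)C)c1C | intermediate
20 | 1-(3-{[2,4,6-tris(benzyloxy)-3-methylphenyl]methyl}-6-ethoxy-2-hydroxy-5-methyl-4-[(triisopropylsilyl)oxy]phenyl)-3-methylbut-2-en-1-one | CCOc1c(C(=O)C=C(C)C)c(O)c(Cc2c(OCc3ccccc3)c(C)c(OCc3ccccc3)cc2OCc2ccccc2)c(O[Si](C(C)C)(C(C)C)C(C)C)c1C | intermediate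
21 | 8-{[2,4,6-tris(benzyloxy)-3-methylphenyl]methyl}-5-ethoxy-2,2,6-trimethyl-7-[(triisopropylsilyl)oxy]-2,3-dihydro-4H-chromen-4-one | CCOc1c(C)c(O[Si](C(C)C)(C(C)C)C(C)C)c(Cc2c(OCc3ccccc3)c(C)c(OCc3ccccc3)cc2OCc2ccccc2)c2OC(C)(C)CC(=O)c12 | intermediate
22 | 8-{[2,4,6-tris(benzyloxy)-3-methyl-5-(2-methylpropanoyl)phenyl]methyl}-5-ethoxy-2,2,6-trimethyl-7-[(triisopropylsilyl)oxy]-2,3-dihydro-4H-chromen-4-one | CCOc1c(C)c(O[Si](C(C)C)(C(C)C)C(C)C)c(Cc2c(OCc3ccccc3)c(C)c(OCc3ccccc3)c(C(=O)C(C)C)c2OCc2ccccc2)c2OC(C)(C)CC(=O)c12 | intermediate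
23 | 8-{[2,4,6-tris(benzyloxy)-3-methyl-5-(2-methylpropanoyl)phenyl]methyl}-5-ethoxy-7-hydroxy-2,2,6-trimethyl-2,3-dihydro-4H-chromen-4-one | CCOc1c(C)c(O)c(Cc2c(OCc3ccccc3)c(C)c(OCc3ccccc3)c(C(=O)C(C)C)c2OCc2ccccc2)c2OC(C)(C)CC(=O)c12 | intermediate
24 | 5,7-dihydroxy-2,2,6-trimethyl-8-{[2,4,6-trihydroxy-3-methyl-5-(2-methylpropanoyl)phenyl]methyl}-2,3-dihydro-4H-chromen-4-one | Cc1c(O)c(Cc2c(O)c(C)c(O)c3c2OC(C)(C)CC3=O)c(O)c(C(=O)C(C)C)c1O | target

**Count and risks**

Total step count: 13. Longest linear sequence: 12 steps (steps 1–5 and 7–13); step 6 is a one-step side branch.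

Steps most likely to fail:

1. Step 7. The 3-alkoxycyclobutenone is a vinylogous ester and may open to the vinylketene only at temperatures at which the siloxyalkyne suffers a 1,3-silyl shift, or the vinylketene may be intercepted by the product phenol. The fallback sets out from 9 and comes back at 17, and makes the same vinylketene 14 at or below room temperature by 1,4-dehydrochlorination. Commercial ethyl 2-methyl-3-oxobutanoate would be treated with HC(OEt)3 and catalytic H2SO4 in EtOH to give ethyl 3-ethoxy-2-methylbut-2-enoate F1. Saponification with LiOH in aqueous THF and careful acidification would give 3-ethoxy-2-methylbut-2-enoic acid F2. (COCl)2 with catalytic DMF would then give 3-ethoxy-2-methylbut-2-enoyl chloride F3. Slow addition of F3 to 9 and Et3N in toluene at 0 °C → rt should give adduct 15 through 14, and warming to 80 °C should complete ring opening and six-electron closure to 17.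

2. Step 13. Cleavage of the ethyl ether may stay incomplete, or the Lewis acid may open the pyranone ring or cut the methylene bridge before the last ether has gone. The fallback sets out from 23 and comes back at 24, and separates the two tasks. Hydrogenolysis (H2, palladium on carbon, EtOAc–MeOH, rt) should remove the three benzyl groups and give 5-ethoxy-7-hydroxy-2,2,6-trimethyl-8-{[2,4,6-trihydroxy-3-methyl-5-(2-methylpropanoyl)phenyl]methyl}-2,3-dihydro-4H-chromen-4-one F4. MgI2·OEt2 in toluene–THF at 60 °C should then cleave the C5 ethyl ether by iodide attack inside the magnesium chelate with the C4 carbonyl, giving 24.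

3. Step 11. Acylation at the doubly flanked ring A position may be slow, the acylium ion may attack the bridge-bearing carbon with loss of the diarylmethane link, or benzyl ethers may be lost to acid. The fallback sets out from 21 and comes back at 22, and uses a small electrophile followed by an organometallic. Vilsmeier–Haack formylation (POCl3, DMF, 0 °C → rt, then aq NaOAc) should give 2,4,6-tris(benzyloxy)-3-({5-ethoxy-2,2,6-trimethyl-4-oxo-7-[(triisopropylsilyl)oxy]-3,4-dihydro-2H-chromen-8-yl}methyl)-5-methylbenzaldehyde F5. i-PrMgCl with CeCl3 in THF at −78 °C should add to the aldehyde in preference to the hindered, peri-substituted chromanone carbonyl and give rac-8-{[2,4,6-tris(benzyloxy)-3-(1-hydroxy-2-methylpropyl)-5-methylphenyl]methyl}-5-ethoxy-2,2,6-trimethyl-7-[(triisopropylsilyl)oxy]-2,3-dihydro-4H-chromen-4-one F6. Dess–Martin periodinane in CH2Cl2 should oxidise F6 to 22.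

**Further compounds**

F1 | step 7 | ethyl 3-ethoxy-2-methylbut-2-enoate (E/Z mixture, geometry lost in 14) | CCOC(C)=C(C)C(=O)OCC
F2 | step 7 | 3-ethoxy-2-methylbut-2-enoic acid | CCOC(C)=C(C)C(=O)O
F3 | step 7 | 3-ethoxy-2-methylbut-2-enoyl chloride | CCOC(C)=C(C)C(=O)Cl
F4 | step 13 | 5-ethoxy-7-hydroxy-2,2,6-trimethyl-8-{[2,4,6-trihydroxy-3-methyl-5-(2-methylpropanoyl)phenyl]methyl}-2,3-dihydro-4H-chromen-4-one | CCOc1c(C)c(O)c(Cc2c(O)c(C)c(O)c(C(=O)C(C)C)c2O)c2OC(C)(C)CC(=O)c12
F5 | step 11 | 2,4,6-tris(benzyloxy)-3-({5-ethoxy-2,2,6-trimethyl-4-oxo-7-[(triisopropylsilyl)oxy]-3,4-dihydro-2H-chromen-8-yl}methyl)-5-methylbenzaldehyde | CCOc1c(C)c(O[Si](C(C)C)(C(C)C)C(C)C)c(Cc2c(OCc3ccccc3)c(C)c(OCc3ccccc3)c(C=O)c2OCc2ccccc2)c2OC(C)(C)CC(=O)c12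
F6 | step 11 | rac-8-{[2,4,6-tris(benzyloxy)-3-(1-hydroxy-2-methylpropyl)-5-methylphenyl]methyl}-5-ethoxy-2,2,6-trimethyl-7-[(triisopropylsilyl)oxy]-2,3-dihydro-4H-chromen-4-one | CCOc1c(C)c(O[Si](C(C)C)(C(C)C)C(C)C)c(Cc2c(OCc3ccccc3)c(C)c(OCc3ccccc3)c(C(O)C(C)C)c2OCc2ccccc2)c2OC(C)(C)CC(=O)c12
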